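1.50 M of reagent is what the 0.50 M of substrate in each of these flasks takes to reach triple product, one reagent per step.

the same everywhere: substrate 0.50 M

| flask | reagent | remark | time |
|---|---|---|---|
| Tuesday's | 0.55 M | run made earlier |  |
| Saturday's | 1.1 M | run made earlier |  |
| Thursday's | 2.1 M | run made earlier |  |
| teal | 0.500 M |  | 25 min |
| green | 1.50 M |  | 25 min |
| grey | 2.00 M |  | 25 min |

| run | time / min | first product / % | triple product / % | substrate / % |
|---|---|---|---|---|
| Tuesday's | 1.00 | 51.3 | 3.9 | 29.5 |
| Tuesday's | 2.00 | 51.9 | 5.3 | 25.1 |
| Tuesday's | 4.00 | 52.3 | 5.1 | 23.7 |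
| Tuesday's | 6.00 | 52.1 | 4.4 | 22.7 |
| Tuesday's | 12.0 | 51.5 | 4.4 | 23.1 |
| Saturday's | 1.00 | 40.7 | 24.1 | 6.1 |
| Saturday's | 2.00 | 32.6 | 32.6 | 3.4 |
| Saturday's | 4.00 | 29.0 | 32.7 | 2.0 |
| Saturday's | 6.00 | 26.4 | 31.7 | 2.3 |
| Saturday's | 12.0 | 25.5 | 30.3 | 1.5 |
| Thursday's | 2.50 | 0.8 | 79.4 | 0.1 |
| Thursday's | 5.00 | 0 | 71.0 | 0.3 |
| Thursday's | 8.00 | 0 | 65.6 | 0 |
| Thursday's | 10.0 | 0 | 64.1 | 0.1 |
| Thursday's | 12.0 | 0.1 | 64.3 | 0.1 |

(each reading ± 0.3 percentage points)



* first product at the end, in percent of the substrate charged, for each flask in turn (teal, green, grey)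

Taken by itself, the first step turns substrate into first product, using one reagent for each substrate. Adding the step from first product to double product lets first product compete with substrate for reagent. Tuesday's first product reads 51.5 % at 12.0 min, beside 23.1 % of substrate, and it barely moves after 1.00 min. Teal's charge is close to Tuesday's, so this reckoning puts teal near that reading.

Adding the third step gives the balance that sorts the flasks: the spare reagent, s = c(reagent) − 3 c(substrate), the charge left over once every substrate has become triple product. It is −1.00 M for teal, 0 M for green and 0.500 M for grey. A negative s makes reagent the limiting reagent and strands first product: Saturday's s of −0.400 M leaves a reading of 25.5 %. A positive s clears it: Thursday's s of 0.600 M gives 0 % at 5.00 min. Green lies between, so this reckoning expects a small remainder there and none in grey, though it puts no figure on green. The remaining change, Thursday's triple product falling from 79.4 % to 64.3 %, is taken to use no reagent and leaves s as it was.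

The forecast gives 51.5 %, 1 % and 0 %, with green on “a slow second-order tail as reagent runs out”.

The flasks give 51.8 %, 1.18 % and <0.001 %, within the margin of the forecast.

    substrate + reagent → first product (k = 0.100 M⁻¹ s⁻¹)
    reagent + first product → double product (k = 0.0450 M⁻¹ s⁻¹)
    reagent + double product → triple product (k = 0.0590 M⁻¹ s⁻¹)
    triple product ⇌ isomer of the product (K = 0.590, k = 0.00220 s⁻¹)
    reagent ⇌ dormant form (K = 0.410, k = 0.00220 s⁻¹)

In green, substrate was down to 0.00808 % by 12.5 min, and the later additions ran on: at 25.0 min, reagent and dormant form together held 0.0255 M, matching the 0.0254 M of additions still owed by first product and double product, as an s of 0 M requires. In grey, first product and double product stood at 0 % and 0 % at 25.0 min, and the s of 0.500 M was found as free reagent plus dormant form, together 0.500 M.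

All runs are calculated with constants of no real substance; the scatter is artificial.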